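**Plan**

- Retrosynthesis: the three MOM ethers are cut first, then the aryl–CH2 bond C5'–C1'' of the geranyl chain. The pyranone is then contracted by taking out C3, so that C4(=O) is bonded to C2 again; this gives a 2-aryl-2-(iodomethyl)benzofuran-3(2H)-one. Last, C2–CH2I and C2–C1' (ketone α-arylation) are cut.
- Forward: the A ring enters as a preformed benzofuran-3(2H)-one. The B ring is joined at C2, CH2I is added at C2, and the five-membered furanone is expanded to the six-membered pyranone by a radical 1,2-acyl shift. The geranyl chain is joined only afterwards, because the thiyl radicals of the key step would scramble its 2'',3''-alkene. MOM removal is last.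
- Enabling feature: furanone C2 carries the ring oxygen O1 and the B-ring aryl and sits next to the C3 ketone. A radical on the exocyclic CH2 adds to C3=O, and cleavage of the old C2–C3 bond gives a planar C2 radical stabilised by O1 and the aryl, now in the six-membered ring.
- Stereochemistry: the only stereocentre, C2 (S), is set in the key step. Both enantiomers of the racemic iodide converge on the same planar C2 radical, and a chiral thiol delivers H to one face.

Key step: step 6

Remark: the chiral thiol of step 6 is a cysteine-based β-turn peptide thiol (Boc-Cys-Pro-Acpc-Phe-NMe2 type, with Pro of the opposite series to Cys and Phe) made separately by routine peptide coupling; the antipode that gives the (S) product would be fixed by a short screen.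

**Step 1**
Reactants: 1 4,6-dihydroxybenzofuran-3(2H)-one
Product: 2 4,6-bis(methoxymethoxy)benzofuran-3(2H)-one
Conditions: MOMCl (2.6 equiv), i-Pr2NEt (3 equiv), CH2Cl2/DMF, 0 °C → rt
Reagents that add atoms: chloromethyl methyl ether, COCCl
Why: Williamson-type O-alkylation of both phenols (the chelated 4-OH reacts with excess reagent) under amine buffering, which leaves the less acidic C2–H2 of the furanone untouched.

**Step 2**
Reactants: 3 4-bromo-3-methoxyphenol
Product: 4 4-bromo-2-iodo-5-methoxyphenol
Conditions: NIS (1.05 equiv), TsOH (10 mol%), MeCN, 0 °C → rt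
Reagents that add atoms: N-iodosuccinimide, O=C1CCC(=O)N1I
Why: Electrophilic aromatic iodination should go to the only unhindered position that is ortho to OH and para to OMe (C6 of 3), the position between OH and OMe being flanked on both sides.

**Step 3**
Reactants: 4 4-bromo-2-iodo-5-methoxyphenol
Product: 5 1-bromo-5-iodo-2-methoxy-4-(methoxymethoxy)benzene
Conditions: MOMCl (1.3 equiv), i-Pr2NEt (1.5 equiv), CH2Cl2, 0 °C → rt
Reagents that add atoms: chloromethyl methyl ether, COCCl
Why: Standard MOM protection of a phenol, giving a B-ring piece whose C–I bond is the more reactive of its two carbon–halogen bonds.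

**Step 4**
Reactants: 2 4,6-bis(methoxymethoxy)benzofuran-3(2H)-one; 5 1-bromo-5-iodo-2-methoxy-4-(methoxymethoxy)benzene
Product: 6 rac-2-[5-bromo-4-methoxy-2-(methoxymethoxy)phenyl]-4,6-bis(methoxymethoxy)benzofuran-3(2H)-one
Conditions: 2, LiHMDS (2.2 equiv), THF, −78 → 0 °C; then 5, Pd2(dba)3 (2.5 mol%), Xantphos (6 mol%), 50 °C, argon; NH4Cl work-up with exclusion of air
Reagents that add atoms: none
Why: Palladium-catalysed α-arylation of a ketone enolate (Buchwald–Hartwig type), in which oxidative addition should take place at C–I in preference to the ortho-methoxy C–Br and the preformed lithium enolate prevents aldol self-condensation; the new C2 centre is formed racemic and enolisable, which is of no consequence.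

**Step 5**
Reactants: 6 rac-2-[5-bromo-4-methoxy-2-(methoxymethoxy)phenyl]-4,6-bis(methoxymethoxy)benzofuran-3(2H)-one
Product: 7 rac-2-[5-bromo-4-methoxy-2-(methoxymethoxy)phenyl]-2-(iodomethyl)-4,6-bis(methoxymethoxy)benzofuran-3(2H)-one
Conditions: NaH (1.1 equiv), THF/DMPU, 0 °C; CH2I2 (5 equiv), rt → 40 °C, argon, dark
Reagents that add atoms: diiodomethane, ICI
Why: C-Alkylation of the doubly stabilised enolate with diiodomethane, as used to make substrates for the Dowd–Beckwith reaction, should give the racemic quaternary neopentyl-type iodide, which cannot enolise and is inert to a second SN2 displacement.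

**Step 6**
Reactants: 7 rac-2-[5-bromo-4-methoxy-2-(methoxymethoxy)phenyl]-2-(iodomethyl)-4,6-bis(methoxymethoxy)benzofuran-3(2H)-one
Product: 8 (2S)-2-[5-bromo-4-methoxy-2-(methoxymethoxy)phenyl]-5,7-bis(methoxymethoxy)chroman-4-one
Conditions: (Me3Si)3SiH (1.3 equiv, syringe pump), chiral cysteine-peptide thiol (10 mol%), V-70 (10 mol%), toluene (0.01 M), 30 °C, dark
Reagents that add atoms: none
Why: Proposed new method: (Me3Si)3Si• abstracts iodine from the neopentyl-type C–I bond, the primary radical adds 3-exo-trig to the C3 ketone, and the cyclopropyloxy radical opens by β-scission of the old C2–C3 bond, so that CH2 ends up between C=O and C2 and the furanone becomes the pyranone (ring expansion by 1,2-acyl shift through a transient three-membered ring, no other ring closure). The closest known reaction types are the Dowd–Beckwith ring expansion of α-(halomethyl) cyclic ketones, which gives racemic products with tin hydride, and polarity-reversal catalysis with chiral thiols, in which an S–H bond is the H-atom donor to a prochiral nucleophilic radical. The ring-expanded C2 radical is planar and stabilised by O1 and the B-ring aryl, so both enantiomers of 7 converge on it and the configuration at C2 is set only by H-atom transfer from the chiral thiol (catalyst control). The step needs the acyl shift to outrun both reduction of the primary radical and the neophyl-type 1,2-aryl shift; the aryl ketone acceptor, the strongly stabilised product radical and low stationary concentrations of silane and thiol should secure this. It also needs the thiol, not the silane, to reduce the C2 radical: the electron-rich α-oxy benzylic radical is polarity-matched with S–H and should react only slowly with the hydridic Si–H. Iodine abstraction from C–I should be far faster than bromine abstraction from the aryl C–Br with this silyl radical, and the substrate holds no alkene that a thiyl radical could isomerise.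

**Step 7**
Reactants: 8 (2S)-2-[5-bromo-4-methoxy-2-(methoxymethoxy)phenyl]-5,7-bis(methoxymethoxy)chroman-4-one; 9 geranyl bromide ((2E)-1-bromo-3,7-dimethylocta-2,6-diene)
Product: 11 (2S)-2-[5-((2E)-3,7-dimethylocta-2,6-dien-1-yl)-4-methoxy-2-(methoxymethoxy)phenyl]-5,7-bis(methoxymethoxy)chroman-4-one, via trimethylstannyl flavanone 10 (not isolated)
Conditions: (Me3Sn)2 (1.2 equiv), Pd(PPh3)4 (5 mol%), toluene, 100 °C; then 9 (1.5 equiv), 60 °C
Reagents that add atoms: hexamethylditin, C[Sn](C)(C)[Sn](C)(C)C (supplies the Me3Sn group of 10 only)
Why: Palladium-catalysed stannylation of the aryl bromide followed by Stille coupling with the allylic bromide through a syn-π-allylpalladium species should deliver the aryl group to the less hindered allyl terminus with the 2E geometry kept, under neutral conditions that leave the base-sensitive C2 centre and the MOM ethers alone.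

**Step 8**
Reactants: 11 (2S)-2-[5-((2E)-3,7-dimethylocta-2,6-dien-1-yl)-4-methoxy-2-(methoxymethoxy)phenyl]-5,7-bis(methoxymethoxy)chroman-4-one
Product: 12 Kuwanon U
Conditions: HCl (1.25 M in MeOH)/THF, 25–35 °C
Reagents that add atoms: none
Why: Acid-catalysed acetal exchange of the three aryl MOM ethers with methanol frees the phenols, while the geranyl chain has no ortho hydroxyl to cyclise onto and flavanone C2, which epimerises by base-induced ring opening, should hold under mild acid.

**Compound list**

1 | 4,6-dihydroxybenzofuran-3(2H)-one | O=C1COc2cc(O)cc(O)c21 | starting material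
2 | 4,6-bis(methoxymethoxy)benzofuran-3(2H)-one | O=C1COc2cc(OCOC)cc(OCOC)c21 | intermediate
3 | 4-bromo-3-methoxyphenol | COc1cc(O)ccc1Br | starting material
4 | 4-bromo-2-iodo-5-methoxyphenol | COc1cc(O)c(I)cc1Br | intermediate
5 | 1-bromo-5-iodo-2-methoxy-4-(methoxymethoxy)benzene | COCOc1cc(OC)c(Br)cc1I | intermediate
6 | rac-2-[5-bromo-4-methoxy-2-(methoxymethoxy)phenyl]-4,6-bis(methoxymethoxy)benzofuran-3(2H)-one | COCOc1cc(OC)c(Br)cc1C1Oc2cc(OCOC)cc(OCOC)c2C1=O | intermediate
7 | rac-2-[5-bromo-4-methoxy-2-(methoxymethoxy)phenyl]-2-(iodomethyl)-4,6-bis(methoxymethoxy)benzofuran-3(2H)-one | COCOc1cc(OC)c(Br)cc1C1(CI)Oc2cc(OCOC)cc(OCOC)c2C1=O | intermediate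
8 | (2S)-2-[5-bromo-4-methoxy-2-(methoxymethoxy)phenyl]-5,7-bis(methoxymethoxy)chroman-4-one | COCOc1cc(OC)c(Br)cc1[C@@H]1CC(=O)c2c(OCOC)cc(OCOC)cc2O1 | intermediate
9 | geranyl bromide, (2E)-1-bromo-3,7-dimethylocta-2,6-diene | BrC/C=C(\C)CCC=C(C)C | starting material
10 | (2S)-2-[4-methoxy-2-(methoxymethoxy)-5-(trimethylstannyl)phenyl]-5,7-bis(methoxymethoxy)chroman-4-one | COCOc1cc(OC)c([Sn](C)(C)C)cc1[C@@H]1CC(=O)c2c(OCOC)cc(OCOC)cc2O1 | intermediate
11 | (2S)-2-[5-((2E)-3,7-dimethylocta-2,6-dien-1-yl)-4-methoxy-2-(methoxymethoxy)phenyl]-5,7-bis(methoxymethoxy)chroman-4-one | COCOc1cc(OC)c(C/C=C(\C)CCC=C(C)C)cc1[C@@H]1CC(=O)c2c(OCOC)cc(OCOC)cc2O1 | intermediate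
12 | Kuwanon U, (2S)-2-[5-((2E)-3,7-dimethylocta-2,6-dien-1-yl)-2-hydroxy-4-methoxyphenyl]-5,7-dihydroxychroman-4-one | COc1cc(O)c([C@@H]2CC(=O)c3c(O)cc(O)cc3O2)cc1C/C=C(\C)CCC=C(C)C | target

**Step count and risks**

Total steps: 8. Longest linear sequence: 7 (steps 2 to 8, from 4-bromo-3-methoxyphenol).

Steps most likely to fail:

1. Step 6 (proposed new method). The facial selectivity of the H-atom transfer to the planar C2 radical may be poor, or the thiol may reduce the primary radical before the acyl shift. Fallback with known chemistry, setting out from 7 and coming back at 8: iodide 7 would be ring-expanded without stereocontrol under the classical Dowd–Beckwith conditions (Bu3SnH by syringe pump, AIBN, benzene, 80 °C) to the racemic bromoflavanone F1. F1 would then be resolved by asymmetric transfer hydrogenation (Cp*RhCl-TsDPEN, HCO2H/Et3N, EtOAc, rt), using the catalyst antipode that reduces the (R)-ketone. This leaves (S)-ketone 8 and converts the unwanted enantiomer into the cis-flavan-4-ol F2, which is removed by chromatography.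

2. Step 5. The ambident benzofuran-3-olate may be alkylated at oxygen instead of C2, or react too slowly with the poor SN2 electrophile. Fallback, setting out from 6 and coming back at 7: the C–C bond would be made by an aldol reaction instead of an alkylation. Ketone 6 with aqueous formaldehyde and catalytic NaHCO3 in THF at rt should give the hydroxymethyl ketone F3, the oxygen adduct of formaldehyde being reversible. The alcohol would then be exchanged for iodide under Appel conditions (PPh3, I2, imidazole, toluene, 60–80 °C) to give 7.

3. Step 7. Stannylation of the hindered, electron-rich aryl bromide may stay incomplete, or the aryl stannane may be protodestannylated before the allyl coupling. Fallback, setting out from 8 and 9 and coming back at 11: the polarity of the coupling would be reversed. Geranyl bromide 9 with Bu3SnLi (THF, −78 °C) gives (E)-geranyltributylstannane F4. F4 would be coupled directly with aryl bromide 8 (Pd2(dba)3, P(t-Bu)3, toluene or DMF, 60–80 °C) to give 11; the linear/branched ratio and the 2E geometry would have to be checked at this point.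

**Further compounds**

F1 | step 6 | rac-2-[5-bromo-4-methoxy-2-(methoxymethoxy)phenyl]-5,7-bis(methoxymethoxy)chroman-4-one | COCOc1cc(OC)c(Br)cc1C1CC(=O)c2c(OCOC)cc(OCOC)cc2O1
F2 | step 6 | (2R,4R)-2-[5-bromo-4-methoxy-2-(methoxymethoxy)phenyl]-5,7-bis(methoxymethoxy)chroman-4-ol | COCOc1cc(OC)c(Br)cc1[C@H]1C[C@@H](O)c2c(OCOC)cc(OCOC)cc2O1
F3 | step 5 | rac-2-[5-bromo-4-methoxy-2-(methoxymethoxy)phenyl]-2-(hydroxymethyl)-4,6-bis(methoxymethoxy)benzofuran-3(2H)-one | COCOc1cc(OC)c(Br)cc1C1(CO)Oc2cc(OCOC)cc(OCOC)c2C1=O
F4 | step 7 | tributyl[(2E)-3,7-dimethylocta-2,6-dien-1-yl]stannane | CCCC[Sn](CCCC)(CCCC)C/C=C(\C)CCC=C(C)C
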